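**Retrosynthetic overview**
1. The seven-membered ring is closed last: the enal (C8=C9, C14 formyl) comes from an intramolecular aldol condensation of a 1,7-dialdehyde; the C6 ester is put on just before.
2. Key C6–C7 bond: a cyclopentane carbaldehyde (C6) is attacked by a propanal homoenolate equivalent (nucleophilic β-carbon C7 carrying C8 and C14 as a masked aldehyde); chelation sets C6.
3. The carbaldehyde comes from a 2-(dimethoxymethyl)cyclopentanone plus an isopropyl nucleophile (sets C4); the acetal carbon is added to an enol silane (sets C5).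
4. The enol silane comes from 3-allylcyclopentenone by catalytic asymmetric conjugate methylation (sets quaternary C1; allyl is the latent C10–C9 aldehyde).
5. Ring order: the five-membered ring is bought, the seven-membered ring is formed in the final step.

Assumption: atom labels C1–C15 follow daucane numbering (C1 quaternary, C4 carbinol, C5 ring-fusion CH, C6 ester carbon, C8=C9 alkene, C14 formyl); the SMILES strings are authoritative for configuration.

**Step 1**
Reactants: 1 3-ethoxycyclopent-2-en-1-one; 2 allylmagnesium bromide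
Product: 4 3-(prop-2-en-1-yl)cyclopent-2-en-1-one, via bromomagnesium alkoxide 3 (not isolated)
Conditions: 2 (1.2 equiv), THF, 0 °C; then 1 M aq. HCl, 0 °C
Reagents that add atoms: water, O
Why: 1,2-Grignard addition to the vinylogous ester followed by acid-mediated carbonyl transposition (Stork–Danheiser sequence); no stereocentre is formed.

**Step 2**
Reactants: 4 3-(prop-2-en-1-yl)cyclopent-2-en-1-one
Product: 6 trimethyl{[(3R)-3-methyl-3-(prop-2-en-1-yl)cyclopent-1-en-1-yl]oxy}silane, via aluminium enolate 5 (not isolated)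
Conditions: AlMe3 (1.4 equiv), Cu(OTf)2 (5 mol %), chiral sulfonate-bearing imidazolinium salt (NHC precursor, 5 mol %), THF, −78 → −30 °C; then TMSOTf (1.5 equiv), −30 → 0 °C
Reagents that add atoms: trimethylaluminium, C[Al](C)C; trimethylsilyl trifluoromethanesulfonate, C[Si](C)(C)OS(=O)(=O)C(F)(F)F
Why: Copper-catalysed asymmetric conjugate addition of methyl creates quaternary C1, the chiral NHC–copper catalyst selecting the enone face (ligand enantiomer chosen for R), and O-silylation fixes the regiodefined enolate.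

**Step 3**
Reactants: 6 trimethyl{[(3R)-3-methyl-3-(prop-2-en-1-yl)cyclopent-1-en-1-yl]oxy}silane
Product: 7 (2S,3R)-2-(dimethoxymethyl)-3-methyl-3-(prop-2-en-1-yl)cyclopentan-1-one
Conditions: HC(OMe)3 (3 equiv), TMSOTf (5 mol %), CH2Cl2, −78 °C
Reagents that add atoms: trimethyl orthoformate, COC(OC)OC
Why: Mukaiyama-type addition of the enol silane to the dimethoxycarbenium ion, the electrophile entering C5 anti to the larger allyl group on C1 (cis to CH3); the selectivity is expected to be moderate (about 3:1), so the minor C5 epimer is separated, re-equilibrated with DBU and recycled.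

**Step 4**
Reactants: 7 (2S,3R)-2-(dimethoxymethyl)-3-methyl-3-(prop-2-en-1-yl)cyclopentan-1-one; 8 isopropylmagnesium chloride
Product: 10 (1R,2R,5R)-2-hydroxy-5-methyl-2-(propan-2-yl)-5-(prop-2-en-1-yl)cyclopentane-1-carbaldehyde, via hydroxy acetal 9 (not isolated)
Conditions: 8 (2 equiv), CeCl3 (2 equiv), THF, −78 → 0 °C; then 1 M aq. HCl, THF, 0 °C → rt
Reagents that add atoms: water, O
Why: Organocerium 1,2-addition (limits enolisation and β-hydride reduction) attacks the ketone face anti to the C5 acetal substituent, setting C4 with OH cis to C5–C6, and the acidic work-up hydrolyses the acetal to the aldehyde, which sits on the face of the two small neighbours (OH and CH3).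

**Step 5**
Reactants: 10 (1R,2R,5R)-2-hydroxy-5-methyl-2-(propan-2-yl)-5-(prop-2-en-1-yl)cyclopentane-1-carbaldehyde; 11 [2-(1,3-dioxolan-2-yl)ethyl]magnesium bromide
Product: 12 (1R,2S,3R)-2-[(1S)-3-(1,3-dioxolan-2-yl)-1-hydroxypropyl]-3-methyl-1-(propan-2-yl)-3-(prop-2-en-1-yl)cyclopentan-1-ol
Conditions: 11 (2.5 equiv), THF, −78 → −40 °C; then H2O
Reagents that add atoms: none
Why: Grignard addition of a propanal homoenolate (d3) equivalent joins the two normally electrophilic carbons C6 and C7; the first equivalent forms the C4 magnesium alkoxide, whose six-membered chelate with the aldehyde leaves open only the face anti to quaternary C1 (Cram chelate control), giving the 6S carbinol (1,3-anti diol).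

**Step 6**
Reactants: 12 (1R,2S,3R)-2-[(1S)-3-(1,3-dioxolan-2-yl)-1-hydroxypropyl]-3-methyl-1-(propan-2-yl)-3-(prop-2-en-1-yl)cyclopentan-1-ol; 13 4-(acetyloxy)benzoyl chloride
Product: 14 (1S)-3-(1,3-dioxolan-2-yl)-1-[(1S,2R,5R)-2-hydroxy-5-methyl-2-(propan-2-yl)-5-(prop-2-en-1-yl)cyclopentyl]propyl 4-(acetyloxy)benzoate
Conditions: 13 (1.3 equiv), Et3N, DMAP (0.2 equiv), CH2Cl2, 0 °C → rt
Reagents that add atoms: none
Why: DMAP-catalysed acylation esterifies the secondary C6 hydroxyl and leaves the tertiary C4 hydroxyl untouched; no stereocentre is affected.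

**Step 7**
Reactants: 14 (1S)-3-(1,3-dioxolan-2-yl)-1-[(1S,2R,5R)-2-hydroxy-5-methyl-2-(propan-2-yl)-5-(prop-2-en-1-yl)cyclopentyl]propyl 4-(acetyloxy)benzoate
Product: 16 (1S)-3-(1,3-dioxolan-2-yl)-1-[(1S,2R,5R)-2-hydroxy-5-methyl-5-(2-oxoethyl)-2-(propan-2-yl)cyclopentyl]propyl 4-(acetyloxy)benzoate, via ozonide 15 (not isolated)
Conditions: O3, CH2Cl2, −78 °C; then Me2S, −78 °C → rt
Reagents that add atoms: ozone, [O-][O+]=O
Why: Ozonolysis with reductive work-up cleaves the only C=C bond and reveals the C9 aldehyde; no stereocentre is affected.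

**Step 8**
Reactants: 16 (1S)-3-(1,3-dioxolan-2-yl)-1-[(1S,2R,5R)-2-hydroxy-5-methyl-5-(2-oxoethyl)-2-(propan-2-yl)cyclopentyl]propyl 4-(acetyloxy)benzoate
Product: 19 (3R,3aS,4S,8aR)-6-formyl-3-hydroxy-8a-methyl-3-(propan-2-yl)-1,2,3,3a,4,5,8,8a-octahydroazulen-4-yl 4-hydroxybenzoate, via dialdehyde 17 (not isolated), via enal acetate 18 (not isolated)
Conditions: 1 M aq. HCl, THF, rt; then pyrrolidine (3 equiv), AcOH (1 equiv), CH2Cl2, rt
Reagents that add atoms: water, O
Why: Acetal hydrolysis gives the 1,7-dialdehyde, amine-catalysed intramolecular aldol condensation (enamine of the unhindered C14 aldehyde attacks the C9 aldehyde, then dehydration) closes the cycloheptene as the conjugated enal with the trans ring fusion fixed by the trans arms on C1 and C5, and excess pyrrolidine frees the phenol by aminolysis of the aryl acetate.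

**Compound list**
1 | 3-ethoxycyclopent-2-en-1-one | CCOC1=CC(=O)CC1 | starting material
2 | allylmagnesium bromide | C=CC[Mg]Br | starting material
3 | bromomagnesium 3-ethoxy-1-(prop-2-en-1-yl)cyclopent-2-en-1-olate (racemic) | CCOC1=CC(CC=C)(O[Mg]Br)CC1 | intermediate (not isolated)
4 | 3-(prop-2-en-1-yl)cyclopent-2-en-1-one | C=CCC1=CC(=O)CC1 | intermediate
5 | dimethylaluminium (3R)-3-methyl-3-(prop-2-en-1-yl)cyclopent-1-en-1-olate | C=CC[C@@]1(C)CCC(O[Al](C)C)=C1 | intermediate (not isolated)
6 | trimethyl{[(3R)-3-methyl-3-(prop-2-en-1-yl)cyclopent-1-en-1-yl]oxy}silane | C=CC[C@@]1(C)CCC(O[Si](C)(C)C)=C1 | intermediate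
7 | (2S,3R)-2-(dimethoxymethyl)-3-methyl-3-(prop-2-en-1-yl)cyclopentan-1-one (acetal carbon cis to CH3) | O=C1CC[C@](C)(CC=C)[C@H]1C(OC)OC | intermediate
8 | isopropylmagnesium chloride | CC(C)[Mg]Cl | starting material
9 | (1R,2R,3R)-2-(dimethoxymethyl)-3-methyl-1-(propan-2-yl)-3-(prop-2-en-1-yl)cyclopentan-1-ol | CC(C)[C@]1(O)CC[C@](C)(CC=C)[C@H]1C(OC)OC | intermediate (not isolated)
10 | (1R,2R,5R)-2-hydroxy-5-methyl-2-(propan-2-yl)-5-(prop-2-en-1-yl)cyclopentane-1-carbaldehyde (CHO, OH and CH3 all cis) | CC(C)[C@]1(O)CC[C@](C)(CC=C)[C@H]1C=O | intermediate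
11 | [2-(1,3-dioxolan-2-yl)ethyl]magnesium bromide | Br[Mg]CCC1OCCO1 | starting material
12 | (1R,2S,3R)-2-[(1S)-3-(1,3-dioxolan-2-yl)-1-hydroxypropyl]-3-methyl-1-(propan-2-yl)-3-(prop-2-en-1-yl)cyclopentan-1-ol | CC(C)[C@]1(O)CC[C@](C)(CC=C)[C@H]1[C@@H](O)CCC2OCCO2 | intermediate
13 | 4-(acetyloxy)benzoyl chloride | CC(=O)Oc1ccc(cc1)C(Cl)=O | starting material
14 | (1S)-3-(1,3-dioxolan-2-yl)-1-[(1S,2R,5R)-2-hydroxy-5-methyl-2-(propan-2-yl)-5-(prop-2-en-1-yl)cyclopentyl]propyl 4-(acetyloxy)benzoate | CC(C)[C@]1(O)CC[C@](C)(CC=C)[C@H]1[C@@H](OC(=O)c2ccc(OC(C)=O)cc2)CCC3OCCO3 | intermediate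
15 | secondary ozonide of 14 (1,2,4-trioxolan-3-ylmethyl group on C1; new ring carbon unassigned) | CC(C)[C@]1(O)CC[C@](C)(CC2OCOO2)[C@H]1[C@@H](OC(=O)c3ccc(OC(C)=O)cc3)CCC4OCCO4 | intermediate (not isolated)
16 | (1S)-3-(1,3-dioxolan-2-yl)-1-[(1S,2R,5R)-2-hydroxy-5-methyl-5-(2-oxoethyl)-2-(propan-2-yl)cyclopentyl]propyl 4-(acetyloxy)benzoate | CC(C)[C@]1(O)CC[C@](C)(CC=O)[C@H]1[C@@H](OC(=O)c2ccc(OC(C)=O)cc2)CCC3OCCO3 | intermediate
17 | (1S)-1-[(1S,2R,5R)-2-hydroxy-5-methyl-5-(2-oxoethyl)-2-(propan-2-yl)cyclopentyl]-4-oxobutyl 4-(acetyloxy)benzoate | CC(C)[C@]1(O)CC[C@](C)(CC=O)[C@H]1[C@@H](OC(=O)c2ccc(OC(C)=O)cc2)CCC=O | intermediate (not isolated)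
18 | (3R,3aS,4S,8aR)-6-formyl-3-hydroxy-8a-methyl-3-(propan-2-yl)-1,2,3,3a,4,5,8,8a-octahydroazulen-4-yl 4-(acetyloxy)benzoate | CC(C)[C@]1(O)CC[C@]2(C)CC=C(C=O)C[C@H](OC(=O)c3ccc(OC(C)=O)cc3)[C@H]21 | intermediate (not isolated)
19 | (3R,3aS,4S,8aR)-6-formyl-3-hydroxy-8a-methyl-3-(propan-2-yl)-1,2,3,3a,4,5,8,8a-octahydroazulen-4-yl 4-hydroxybenzoate | CC(C)[C@]1(O)CC[C@]2(C)CC=C(C=O)C[C@H](OC(=O)c3ccc(O)cc3)[C@H]21 | target

**Totals and risks**
Total step count: 8. Longest linear sequence: 8.

The three steps most likely to fail: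

Step 4 (isopropyl addition to a hindered, enolisable ketone, then acid hydrolysis to a dehydration-prone aldol). The fallback sets out from 7 and comes back at 9. Prop-1-en-2-ylmagnesium bromide with CeCl3 (an sp2 nucleophile that is smaller and cannot reduce by β-hydride transfer) is added to 7 to give the isopropenyl carbinol F1. Hydrogen-atom-transfer hydrogenation with tris(dipivaloylmethanato)manganese, Mn(dpm)3, PhSiH3 and t-BuOOH in i-PrOH then reduces only the 1,1-disubstituted alkene, leaving the monosubstituted allyl group, and gives 9, which is hydrolysed to 10 as before.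

Step 5 (key addition: a very hindered aldehyde, possible reduction or retro-aldol, and stereocontrol that rests on chelation).

Step 8 (seven-membered aldol condensation: which aldehyde acts as the enamine, oligomerisation, and the deacetylation in the same pot). The fallback sets out from 14 and comes back at 18, closing the ring by olefin metathesis. The dioxolane of 14 is hydrolysed (PPTS, aqueous acetone) to the aldehyde F2, which is α-methylenated with N,N-dimethylmethyleneiminium iodide and Et3N to the 2-substituted acrolein F3. Ring closure between the allyl group and the new methylene with the second-generation Hoveyda–Grubbs catalyst gives 18 with the C8=C9 bond and formyl group in place, and pyrrolidine then gives 19.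

The facial selectivity of step 3 is the other soft spot; it is handled there by separation and recycling of the C5 epimer.

**Further compounds**
F1 | step 4 | isopropenyl analogue of 9: 2-(dimethoxymethyl)-3-methyl-1-(prop-1-en-2-yl)-3-(prop-2-en-1-yl)cyclopentan-1-ol, same spatial arrangement as 9 | C=C(C)[C@]1(O)CC[C@](C)(CC=C)[C@H]1C(OC)OC
F2 | step 8 | (1S)-1-[(1S,2R,5R)-2-hydroxy-5-methyl-2-(propan-2-yl)-5-(prop-2-en-1-yl)cyclopentyl]-4-oxobutyl 4-(acetyloxy)benzoate | CC(C)[C@]1(O)CC[C@](C)(CC=C)[C@H]1[C@@H](OC(=O)c2ccc(OC(C)=O)cc2)CCC=O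
F3 | step 8 | α-methylene aldehyde from F2: 3-formyl-1-[2-hydroxy-5-methyl-2-(propan-2-yl)-5-(prop-2-en-1-yl)cyclopentyl]but-3-en-1-yl 4-(acetyloxy)benzoate, same spatial arrangement as F2 | CC(C)[C@]1(O)CC[C@](C)(CC=C)[C@H]1[C@@H](OC(=O)c2ccc(OC(C)=O)cc2)CC(=C)C=O
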